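**Retrosynthetic overview**

1. The last bond is C8–C9, made by Stille coupling of a core E-vinyl iodide with an east stannyl dienamide built from propargyl alcohol, triethyl phosphonoacetate and the aminocyclopentenone obtained from cyclopentane-1,3-dione.
2. The west amide comes from N-acylation of a 2-amino-5,6-epoxy enone with (2E,4E,6E)-8-methylnona-2,4,6-trienoyl chloride (vinylogous Horner–Wadsworth–Emmons); the amino enone arises from an α-azido ketone by loss of N2.
3. In the core, the azide (SN2 at S5), the oxirane (3α oxygen displacing a 2β mesylate) and the quaternary carbinol all derive from the β-1,2-diol formed by OsO4 syn-dihydroxylation of methyl 3,4-O-isopropylidene shikimate; the ester carbon is extended to the iodovinyl group by reduction and Takai olefination.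
4. Feature on which the strategy rests: round the six-membered ring, C4–C5–C6–C1–C2 carry O, O, O, O, N without a gap, C3 is the only unsubstituted CH, and the single exocyclic carbon C7 sits on C4. This is shikimic acid carbon for carbon (S1=C4, S2=C5, S3=C6, S4=C1, S5=C2, S6=C3, carboxyl S7=C7) after oxygenation of its alkene, and the oxirane oxygen on C6, trans to the C4 hydroxyl, is the acid's own 3α oxygen.
5. Ring order: carbocycle bought (shikimic acid); temporary dioxolane (step 2); transient osmate ring (step 3); oxirane (step 10); the cyclopentenone ring arrives ready-made with the east fragment in the final coupling.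

Key step: step 3

Remark on the chemistry: up to the azido ketone the ring is described in shikimate numbering (S1–S7). α is the face carrying the C3 and C4 hydroxyls of shikimic acid and β the face carrying its C5 hydroxyl. From the imino ketone onward the target numbering is used (C1 ketone, C2 nitrogen-bearing carbon, C4 carbinol, C5/C6 oxirane). (E)-4-Methylpent-2-enal and triethyl 4-phosphonocrotonate are taken as purchasable.

**Core, steps 1–12**

Step 1
Reactants: 1 (−)-shikimic acid
Product: 2 methyl shikimate
Conditions: MeOH, camphorsulfonic acid (cat.), reflux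
Reagents that add atoms: methanol, CO
Why: Fischer esterification in excess methanol should convert the carboxylic acid into the methyl ester without touching the three carbinol centres.

Step 2
Reactants: 2 methyl shikimate
Product: 3 methyl 3,4-O-isopropylidene shikimate (dioxolane on the 3α,4α-diol, 5β-OH free)
Conditions: Me2C(OMe)2, p-TsOH·H2O (cat.), acetone, rt
Reagents that add atoms: 2,2-dimethoxypropane, COC(C)(C)OC
Why: Acid-catalysed transketalisation should bridge only the cis 3α,4α-diol, because a five-membered ketal across the trans 4α,5β pair would be strained, so the 5β hydroxyl stays free.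

Step 3
Reactants: 3 methyl 3,4-O-isopropylidene shikimate
Product: 5 methyl 1β,2β,5β-trihydroxy-3α,4α-(isopropylidenedioxy)cyclohexane-1α-carboxylate, via cyclic osmate ester 4 (not isolated)
Conditions: OsO4 (5 mol %), NMO (1.5 equiv), MeSO2NH2 (1 equiv), acetone/H2O 4:1, rt
Reagents that add atoms: osmium tetroxide, O=[Os](=O)(=O)=O; N-methylmorpholine N-oxide, C[N+]1([O-])CCOCC1; water, O
Why: The S1=S2 alkene and two oxo ligands of OsO4 combine in a concerted, suprafacial (3+2) cycloaddition to the five-membered osmate ester 4 of hexavalent osmium, which NMO oxidises and water hydrolyses (the sulfonamide speeding this turnover), releasing the syn-diol and returning OsO4; this is the Upjohn dihydroxylation, familiar for cyclohexenecarboxylates bearing an allylic ketal. The only ring closed is the transient osmium-containing dioxolane, formed by cycloaddition with both C–O bonds made on one face. The two new stereocentres, the quaternary carbinol S1 (future C4) and S2 (future C5), are set together by the cis-fused acetonide, whose allylic S3 oxygen and methyl groups cover the α face, so osmium should add from the β face, anti to the allylic C–O bond. Only β-facial selectivity is required, since 3 holds a single alkene and the homoallylic 5β hydroxyl is remote and pseudo-equatorial; the low reactivity of the enoate is met by the amine-oxide turnover and the accelerant. The product carries the β oxygen on S2 trans to the α oxygen on S3, which is the arrangement needed for the later oxirane closure with inversion.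

Step 4
Reactants: 5 triol ester
Product: 6 methyl 1β-hydroxy-2β,5β-bis(methanesulfonyloxy)-3α,4α-(isopropylidenedioxy)cyclohexane-1α-carboxylate
Conditions: MsCl (2.3 equiv), Et3N, CH2Cl2, −10 to 0 °C
Reagents that add atoms: methanesulfonyl chloride, CS(=O)(=O)Cl
Why: Sulfonylation through sulfene should be fast on the two secondary hydroxyls and slow on the hindered tertiary α-hydroxy-ester hydroxyl, giving the 2β,5β-dimesylate with no change at any stereocentre.

Step 5
Reactants: 6 bis-mesylate with free tertiary hydroxyl
Product: 7 methyl 1β-(tert-butyldimethylsilyloxy)-2β,5β-bis(methanesulfonyloxy)-3α,4α-(isopropylidenedioxy)cyclohexane-1α-carboxylate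
Conditions: TBSOTf, 2,6-lutidine, CH2Cl2, 0 °C to rt
Reagents that add atoms: tert-butyldimethylsilyl triflate, CC(C)(C)[Si](C)(C)OS(=O)(=O)C(F)(F)F
Why: The silyl triflate should silylate even this tertiary alcohol, and the resulting ether later prevents the S1 oxygen from opening the oxirane (Payne rearrangement) and suppresses ketol and retro-aldol pathways.

Step 6
Reactants: 7 silyl ether ester
Product: 8 1β-(tert-butyldimethylsilyloxy)-2β,5β-bis(methanesulfonyloxy)-3α,4α-(isopropylidenedioxy)cyclohexane-1α-carbaldehyde
Conditions: i-Bu2AlH (1.3 equiv), CH2Cl2, −78 °C; aq. potassium sodium tartrate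
Reagents that add atoms: none
Why: Partial hydride reduction of an α-silyloxy ester should stop at the aldehyde because the aluminium hemiacetal is held by chelation to the α oxygen until work-up, while the mesylates are inert and the quaternary α carbon can neither epimerise nor eliminate.

Step 7
Reactants: 8 aldehyde
Product: 9 1α-[(E)-2-iodoethenyl]-1β-(tert-butyldimethylsilyloxy)-3α,4α-(isopropylidenedioxy)cyclohexane-2β,5β-diyl dimethanesulfonate
Conditions: CHI3 (2 equiv), CrCl2 (6 equiv), dioxane/THF 6:1, 0 °C to rt, dark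
Reagents that add atoms: iodoform, IC(I)I
Why: In the Takai olefination the geminal dichromium species formed from iodoform and divalent chromium adds to the aldehyde and eliminates to the E-vinyl iodide (new carbon C8), under non-basic conditions that leave both mesylates in place.

Step 8
Reactants: 9 vinyl iodide bis-mesylate
Product: 10 5α-azido-1α-[(E)-2-iodoethenyl]-1β-(tert-butyldimethylsilyloxy)-3α,4α-(isopropylidenedioxy)cyclohexan-2β-yl methanesulfonate
Conditions: NaN3 (4 equiv), DMF, 65–70 °C
Reagents that add atoms: sodium azide, [Na+].[N-]=[N+]=[N-]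
Why: SN2 displacement by azide should invert S5 (5β mesylate to 5α azide), whereas the S2 mesylate, flanked by the quaternary S1 and the ketal carbon S3, is neopentyl-like and should remain; the temperature is held down to limit E2 elimination and azide–alkene cycloaddition.

Step 9
Reactants: 10 azido mesylate acetonide
Product: 11 5α-azido-3α,4α-dihydroxy-1α-[(E)-2-iodoethenyl]-1β-(tert-butyldimethylsilyloxy)cyclohexan-2β-yl methanesulfonate
Conditions: TFA/H2O 4:1, CH2Cl2, 0 °C to rt
Reagents that add atoms: none
Why: Acid hydrolysis should cleave the isopropylidene ketal while the hindered tertiary silyl ether, the mesylate, the azide and the vinyl iodide tolerate aqueous TFA.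

Step 10
Reactants: 11 azido diol mesylate
Product: 12 5α-azido-2α,3α-epoxy-1α-[(E)-2-iodoethenyl]-1β-(tert-butyldimethylsilyloxy)cyclohexan-4α-ol
Conditions: K2CO3 (1.5 equiv), MeOH, 0 °C to rt
Reagents that add atoms: none
Why: The 3α alkoxide should displace the anti 2β mesylate in a 3-exo-tet Williamson closure with inversion at S2, placing the oxirane on the α face anti to the 1β silyloxy group; the 4α hydroxyl is cis to the oxirane and cannot rearrange it, and the S1 oxygen is blocked.

Step 11
Reactants: 12 azido epoxy alcohol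
Product: 13 5α-azido-2α,3α-epoxy-1α-[(E)-2-iodoethenyl]-1β-(tert-butyldimethylsilyloxy)cyclohexan-4-one
Conditions: Dess–Martin periodinane (1.5 equiv), CH2Cl2, 0 °C to rt
Reagents that add atoms: none
Why: Dess–Martin oxidation of the secondary carbinol under nearly neutral conditions should give the ketone without disturbing oxirane, azide or silyl ether, and any epimerisation at S5 is harmless because that centre becomes trigonal in the next step.

Step 12
Reactants: 13 azido epoxy ketone
Product: 15 2-amino-5α,6α-epoxy-4α-[(E)-2-iodoethenyl]-4β-(tert-butyldimethylsilyloxy)cyclohex-2-en-1-one, via imino ketone 14 (not isolated)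
Conditions: Et3N (1.5 equiv), CH2Cl2, 0 °C to rt (N2 evolution); crude product used directly
Reagents that add atoms: none
Why: Base-induced dinitrogen loss from a cyclic α-azido ketone (deprotonation at the azide-bearing carbon, expulsion of N2 to the α-imino ketone, tautomerisation) should give the conjugated 2-amino enone, the double bond being able to form only toward C3 because the other neighbour is the carbonyl, and the mild amine base should spare the epoxy ketone.

**West chain, steps 13–17**

Step 13
Reactants: 16 (E)-4-methylpent-2-enal; 17 triethyl 4-phosphonocrotonate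
Product: 18 ethyl (2E,4E,6E)-8-methylnona-2,4,6-trienoate
Conditions: LiN(SiMe3)2, THF, −78 to 0 °C
Reagents that add atoms: none
Why: The vinylogous Horner–Wadsworth–Emmons olefination of the enal with the stabilised phosphonate anion should form the new C4=C5 bond with E geometry and leave the two existing E alkenes unchanged.

Step 14
Reactants: 18 trienoate ester
Product: 19 (2E,4E,6E)-8-methylnona-2,4,6-trienoic acid
Conditions: LiOH, THF/MeOH/H2O, rt; then 1 M HCl
Reagents that add atoms: lithium hydroxide, [Li+].[OH-]
Why: Saponification of the ethyl ester should deliver the acid, and crystallisation at this stage removes any minor 4Z isomer.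

Step 15
Reactants: 19 trienoic acid
Product: 20 (2E,4E,6E)-8-methylnona-2,4,6-trienoyl chloride
Conditions: (COCl)2, DMF (cat.), CH2Cl2, 0 °C to rt; used fresh
Reagents that add atoms: oxalyl chloride, ClC(=O)C(Cl)=O
Why: Chlorination through the catalytic chloroiminium species proceeds under neutral conditions that should preserve the all-E triene.

Step 16
Reactants: 15 2-amino epoxy enone; 20 trienoyl chloride
Product: 21 (2E,4E,6E)-N-[5α,6α-epoxy-4α-((E)-2-iodoethenyl)-1-oxo-4β-(tert-butyldimethylsilyloxy)cyclohex-2-en-2-yl]-8-methylnona-2,4,6-trienamide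
Conditions: pyridine, DMAP (cat.), CH2Cl2, −20 to 0 °C
Reagents that add atoms: none
Why: Nucleophilic-catalysed N-acylation of the primary enamine nitrogen should give the enamide, since the only oxygen nucleophile is silylated and the low temperature with a weak base avoids ketene formation from the acid chloride.

Step 17
Reactants: 21 silylated west-acylated core
Product: 22 (2E,4E,6E)-N-[5α,6α-epoxy-4β-hydroxy-4α-((E)-2-iodoethenyl)-1-oxocyclohex-2-en-2-yl]-8-methylnona-2,4,6-trienamide
Conditions: HF·pyridine, pyridine, THF, 0 °C to rt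
Reagents that add atoms: none
Why: Fluoride cleavage of the Si–O bond, driven by Si–F bond formation, should free the tertiary alcohol under buffered, slightly acidic conditions that never generate the alkoxide able to attack the neighbouring oxirane.

**East fragment, steps 18–24**

Step 18
Reactants: 23 propargyl alcohol
Product: 24 (E)-3-(tributylstannyl)prop-2-en-1-ol
Conditions: Bu3SnH, AIBN (cat.), neat, 80 °C; chromatography
Reagents that add atoms: tributyltin hydride, CCCC[SnH](CCCC)CCCC
Why: Radical hydrostannation of the terminal alkyne, with reversible stannyl radical addition equilibrating the isomers, should favour the E β-stannyl alkene, which is separated from the Z and 2-stannyl isomers.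

Step 19
Reactants: 24 stannyl allylic alcohol
Product: 25 (E)-3-(tributylstannyl)prop-2-enal
Conditions: MnO2, CH2Cl2, rt
Reagents that add atoms: none
Why: MnO2 oxidises allylic alcohols selectively to enals under neutral conditions, so the C–Sn bond and the E geometry should be retained.

Step 20
Reactants: 25 stannyl enal
Product: 26 ethyl (2E,4E)-5-(tributylstannyl)penta-2,4-dienoate
Conditions: (EtO)2P(O)CH2CO2Et, NaH, THF, 0 °C to rt
Reagents that add atoms: triethyl phosphonoacetate, CCOC(=O)CP(=O)(OCC)OCC
Why: The Horner–Wadsworth–Emmons reaction of a stabilised phosphonate with the enal should give the E enoate and bring in C12 and C13.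

Step 21
Reactants: 26 stannyl dienoate
Product: 27 (2E,4E)-5-(tributylstannyl)penta-2,4-dienoic acid
Conditions: LiOH, THF/MeOH/H2O, rt; then 0.5 M HCl to pH 5, 0 °C
Reagents that add atoms: lithium hydroxide, [Li+].[OH-]
Why: Saponification should give the acid, the vinyl–tin bond being stable to hydroxide and to a cold, only mildly acidic work-up.

Step 22
Reactants: 28 cyclopentane-1,3-dione
Product: 29 2-(hydroxyimino)cyclopentane-1,3-dione
Conditions: NaNO2, aq. HCl, 0 °C
Reagents that add atoms: sodium nitrite, [Na+].[O-]N=O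
Why: Nitrosation of the enolised 1,3-dione at its central carbon by nitrous acid, followed by tautomerisation, should give the oxime.

Step 23
Reactants: 29 oxime
Product: 30 2-amino-3-hydroxycyclopent-2-enone hydrochloride
Conditions: H2 (1 atm), 10% Pd/C, MeOH, HCl, rt
Reagents that add atoms: hydrogen chloride, Cl
Why: Catalytic hydrogenation should reduce the oxime to the primary amine, which enolises and is trapped as the hydrochloride so that it cannot self-condense.

Step 24
Reactants: 27 stannyl dienoic acid; 30 aminocyclopentenone hydrochloride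
Product: 33 (2E,4E)-N-(2-hydroxy-5-oxocyclopent-1-en-1-yl)-5-(tributylstannyl)penta-2,4-dienamide, via pivalic mixed anhydride 31 (not isolated), via O-acyl enol ester 32 (not isolated)
Conditions: t-BuCOCl, Et3N, THF, 0 °C; then 30, Et3N, DMF, 0 °C to rt
Reagents that add atoms: none
Why: The mixed anhydride should be attacked at its less hindered dienoyl carbonyl by the acidic enol oxygen, and the acyl group should then shift from oxygen to the adjacent nitrogen through a five-membered transition state to give the stable amide, all under non-acidic conditions that keep the C–Sn bond.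

**Final coupling, step 25**

Step 25
Reactants: 22 west-acylated core vinyl iodide; 33 east stannyl dienamide
Product: 34 target CNP0215439.3, (2E,4E,6E)-N-[(4S,5S,6R)-5,6-epoxy-4-hydroxy-4-{(1E,3E,5E)-7-[(2-hydroxy-5-oxocyclopent-1-en-1-yl)amino]-7-oxohepta-1,3,5-trienyl}-1-oxocyclohex-2-en-2-yl]-8-methylnona-2,4,6-trienamide
Conditions: PdCl2(MeCN)2 (10 mol %), DMF, rt, dark
Reagents that add atoms: none
Why: In the Stille coupling the vinyl iodide adds oxidatively to zerovalent palladium formed in situ, the dienyl group is transferred from tin and reductive elimination forms C8–C9 with retention at both alkenes, under ligand-free room-temperature conditions mild enough for the epoxy enone, the free tertiary alcohol and the polyenes.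

**Compound list**

1 | (−)-shikimic acid, (3R,4S,5R)-3,4,5-trihydroxycyclohex-1-ene-1-carboxylic acid | OC(=O)C1=C[C@@H](O)[C@@H](O)[C@H](O)C1 | starting material
2 | methyl shikimate | COC(=O)C1=C[C@@H](O)[C@@H](O)[C@H](O)C1 | intermediate
3 | methyl 3,4-O-isopropylidene shikimate | COC(=O)C1=C[C@H]2OC(C)(C)O[C@H]2[C@H](O)C1 | intermediate
4 | cyclic osmate ester bridging the 1β and 2β oxygens of 3 (OsO2 unit, hexavalent osmium) | COC(=O)[C@@]1(O[Os](=O)(=O)O2)[C@H]2[C@H]3OC(C)(C)O[C@H]3[C@H](O)C1 | intermediate
5 | methyl 1β,2β,5β-trihydroxy-3α,4α-(isopropylidenedioxy)cyclohexane-1α-carboxylate | COC(=O)[C@@]1(O)[C@H](O)[C@H]2OC(C)(C)O[C@H]2[C@H](O)C1 | intermediate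
6 | methyl 1β-hydroxy-2β,5β-bis(methanesulfonyloxy)-3α,4α-(isopropylidenedioxy)cyclohexane-1α-carboxylate | COC(=O)[C@@]1(O)[C@H](OS(C)(=O)=O)[C@H]2OC(C)(C)O[C@H]2[C@H](OS(C)(=O)=O)C1 | intermediate
7 | methyl 1β-(tert-butyldimethylsilyloxy)-2β,5β-bis(methanesulfonyloxy)-3α,4α-(isopropylidenedioxy)cyclohexane-1α-carboxylate | COC(=O)[C@@]1(O[Si](C)(C)C(C)(C)C)[C@H](OS(C)(=O)=O)[C@H]2OC(C)(C)O[C@H]2[C@H](OS(C)(=O)=O)C1 | intermediate
8 | 1β-(tert-butyldimethylsilyloxy)-2β,5β-bis(methanesulfonyloxy)-3α,4α-(isopropylidenedioxy)cyclohexane-1α-carbaldehyde | O=C[C@@]1(O[Si](C)(C)C(C)(C)C)[C@H](OS(C)(=O)=O)[C@H]2OC(C)(C)O[C@H]2[C@H](OS(C)(=O)=O)C1 | intermediate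
9 | 1α-[(E)-2-iodoethenyl]-1β-(tert-butyldimethylsilyloxy)-3α,4α-(isopropylidenedioxy)cyclohexane-2β,5β-diyl dimethanesulfonate | I/C=C/[C@@]1(O[Si](C)(C)C(C)(C)C)[C@H](OS(C)(=O)=O)[C@H]2OC(C)(C)O[C@H]2[C@H](OS(C)(=O)=O)C1 | intermediate
10 | 5α-azido-1α-[(E)-2-iodoethenyl]-1β-(tert-butyldimethylsilyloxy)-3α,4α-(isopropylidenedioxy)cyclohexan-2β-yl methanesulfonate | I/C=C/[C@@]1(O[Si](C)(C)C(C)(C)C)[C@H](OS(C)(=O)=O)[C@H]2OC(C)(C)O[C@H]2[C@@H](N=[N+]=[N-])C1 | intermediate
11 | 5α-azido-3α,4α-dihydroxy-1α-[(E)-2-iodoethenyl]-1β-(tert-butyldimethylsilyloxy)cyclohexan-2β-yl methanesulfonate | I/C=C/[C@@]1(O[Si](C)(C)C(C)(C)C)[C@H](OS(C)(=O)=O)[C@@H](O)[C@@H](O)[C@@H](N=[N+]=[N-])C1 | intermediate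
12 | 5α-azido-2α,3α-epoxy-1α-[(E)-2-iodoethenyl]-1β-(tert-butyldimethylsilyloxy)cyclohexan-4α-ol | I/C=C/[C@@]1(O[Si](C)(C)C(C)(C)C)[C@H]2O[C@H]2[C@@H](O)[C@@H](N=[N+]=[N-])C1 | intermediate
13 | 5α-azido-2α,3α-epoxy-1α-[(E)-2-iodoethenyl]-1β-(tert-butyldimethylsilyloxy)cyclohexan-4-one | I/C=C/[C@@]1(O[Si](C)(C)C(C)(C)C)[C@H]2O[C@H]2C(=O)[C@@H](N=[N+]=[N-])C1 | intermediate
14 | 5α,6α-epoxy-2-imino-4α-[(E)-2-iodoethenyl]-4β-(tert-butyldimethylsilyloxy)cyclohexan-1-one | N=C1C[C@@](O[Si](C)(C)C(C)(C)C)(/C=C/I)[C@H]2O[C@H]2C1=O | intermediate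
15 | 2-amino-5α,6α-epoxy-4α-[(E)-2-iodoethenyl]-4β-(tert-butyldimethylsilyloxy)cyclohex-2-en-1-one | NC1=C[C@@](O[Si](C)(C)C(C)(C)C)(/C=C/I)[C@H]2O[C@H]2C1=O | intermediate
16 | (E)-4-methylpent-2-enal | CC(C)/C=C/C=O | starting material
17 | triethyl 4-phosphonocrotonate | CCOC(=O)/C=C/CP(=O)(OCC)OCC | starting material
18 | ethyl (2E,4E,6E)-8-methylnona-2,4,6-trienoate | CCOC(=O)/C=C/C=C/C=C/C(C)C | intermediate
19 | (2E,4E,6E)-8-methylnona-2,4,6-trienoic acid | OC(=O)/C=C/C=C/C=C/C(C)C | intermediate
20 | (2E,4E,6E)-8-methylnona-2,4,6-trienoyl chloride | CC(C)/C=C/C=C/C=C/C(Cl)=O | intermediate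
21 | (2E,4E,6E)-N-[5α,6α-epoxy-4α-((E)-2-iodoethenyl)-1-oxo-4β-(tert-butyldimethylsilyloxy)cyclohex-2-en-2-yl]-8-methylnona-2,4,6-trienamide | CC(C)/C=C/C=C/C=C/C(=O)NC1=C[C@@](O[Si](C)(C)C(C)(C)C)(/C=C/I)[C@H]2O[C@H]2C1=O | intermediate
22 | (2E,4E,6E)-N-[5α,6α-epoxy-4β-hydroxy-4α-((E)-2-iodoethenyl)-1-oxocyclohex-2-en-2-yl]-8-methylnona-2,4,6-trienamide | CC(C)/C=C/C=C/C=C/C(=O)NC1=C[C@@](O)(/C=C/I)[C@H]2O[C@H]2C1=O | intermediate
23 | propargyl alcohol | OCC#C | starting material
24 | (E)-3-(tributylstannyl)prop-2-en-1-ol | CCCC[Sn](CCCC)(CCCC)/C=C/CO | intermediate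
25 | (E)-3-(tributylstannyl)prop-2-enal | CCCC[Sn](CCCC)(CCCC)/C=C/C=O | intermediate
26 | ethyl (2E,4E)-5-(tributylstannyl)penta-2,4-dienoate | CCCC[Sn](CCCC)(CCCC)/C=C/C=C/C(=O)OCC | intermediate
27 | (2E,4E)-5-(tributylstannyl)penta-2,4-dienoic acid | CCCC[Sn](CCCC)(CCCC)/C=C/C=C/C(=O)O | intermediate
28 | cyclopentane-1,3-dione | O=C1CCC(=O)C1 | starting material
29 | 2-(hydroxyimino)cyclopentane-1,3-dione | ON=C1C(=O)CCC1=O | intermediate
30 | 2-amino-3-hydroxycyclopent-2-enone hydrochloride | NC1=C(O)CCC1=O.Cl | intermediate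
31 | (2E,4E)-5-(tributylstannyl)penta-2,4-dienoic pivalic anhydride | CCCC[Sn](CCCC)(CCCC)/C=C/C=C/C(=O)OC(=O)C(C)(C)C | intermediate
32 | 2-amino-3-oxocyclopent-1-en-1-yl (2E,4E)-5-(tributylstannyl)penta-2,4-dienoate | CCCC[Sn](CCCC)(CCCC)/C=C/C=C/C(=O)OC1=C(N)C(=O)CC1 | intermediate
33 | (2E,4E)-N-(2-hydroxy-5-oxocyclopent-1-en-1-yl)-5-(tributylstannyl)penta-2,4-dienamide | CCCC[Sn](CCCC)(CCCC)/C=C/C=C/C(=O)NC1=C(O)CCC1=O | intermediate
34 | CNP0215439.3, (4S,5S,6R) epoxyquinol bis-amide (C4 hydroxyl β, oxirane and heptatrienyl chain α, all chain alkenes E) | CC(C)/C=C/C=C/C=C/C(=O)NC1=C[C@@](O)(/C=C/C=C/C=C/C(=O)NC2=C(O)CCC2=O)[C@H]2O[C@H]2C1=O | target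

**Step count and risks**

Total step count: 25. Longest linear sequence: 15 steps (steps 1–12, 16, 17 and 25, from shikimic acid).

Steps most likely to fail:

Step 8. The azide displacement at S5 may be slow because the α-face trajectory is screened by the ketal oxygen on S4 and the α-iodovinyl group on S1. E2 loss of the mesylate toward S6, participation by the ketal oxygen, or intramolecular azide–alkene cycloaddition of the product at the temperature required could then take over. The fallback brings nitrogen in by epoxide opening instead of sulfonate displacement; it sets out from 9 and comes back at 15. Hydrolysis of the acetonide of 9 (TFA/H2O) would give the diol bis-mesylate F1. K2CO3 in MeOH would close two oxiranes at once (O3 onto S2, O4 onto S5, each anti to its mesylate) to the α,α-bis-epoxide F2. NaN3 with NH4Cl in aqueous MeOH at 60 °C would open the S4–S5 oxirane at its distal, non-neopentyl carbon S5, attack at S3 or S4 being retarded by the adjacent C–O bond, to give the 5β-azido 4α-alcohol F3, the S5 epimer of 12. Dess–Martin oxidation would give the epimeric azido ketone F4, and Et3N would convert it into 15, since the S5 centre becomes trigonal.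

Step 12. The free 2-amino enone may self-condense to dihydropyrazines, or the base may open the α,β-epoxy ketone, before the nitrogen is acylated. The fallback acylates nitrogen at the amine oxidation level and introduces the unsaturation afterwards; it sets out from 12 and comes back at 21. Staudinger reduction of 12 (PMe3, THF/H2O) would give the amino epoxy alcohol F5. Acylation with 20 (Et3N, CH2Cl2, −20 °C, amine ahead of the hindered secondary alcohol) would give the hydroxy amide F6, and Dess–Martin oxidation the α-amido ketone F7. Deprotonation with LiN(SiMe3)2 (2.2 equiv) and PhSeBr at −78 °C would give the α-phenylselenide F8 at the only enolisable α carbon. Oxidation with H2O2/pyridine at 0 °C would trigger selenoxide syn-elimination toward the S6 hydrogen and give 21.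

Step 17. Cleavage of the hindered tertiary silyl ether may be slow, with fluoride or acid opening the oxirane or degrading the polyene during a prolonged reaction. The fallback removes the silyl group before the enamide and triene exist; it sets out from 13 and comes back at 22. Aqueous HF in MeCN (0 °C to rt) on the robust azido ketone 13 would give the hydroxy azido ketone F9. Et3N, too weak a base to form the tertiary alkoxide, would convert it into the free-hydroxy amino enone F10. Acylation with 20 (pyridine, no DMAP, −20 °C, tertiary alcohol unreactive) would give 22.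

**Further compounds**

F1 | step 8 | 3α,4α-dihydroxy-1α-[(E)-2-iodoethenyl]-1β-(tert-butyldimethylsilyloxy)cyclohexane-2β,5β-diyl dimethanesulfonate | I/C=C/[C@@]1(O[Si](C)(C)C(C)(C)C)[C@H](OS(C)(=O)=O)[C@@H](O)[C@@H](O)[C@H](OS(C)(=O)=O)C1
F2 | step 8 | 2α,3α:4α,5α-diepoxy-1α-[(E)-2-iodoethenyl]-1β-(tert-butyldimethylsilyloxy)cyclohexane | I/C=C/[C@@]1(O[Si](C)(C)C(C)(C)C)[C@H]2O[C@H]2[C@H]3O[C@H]3C1
F3 | step 8 | 5β-azido-2α,3α-epoxy-1α-[(E)-2-iodoethenyl]-1β-(tert-butyldimethylsilyloxy)cyclohexan-4α-ol | I/C=C/[C@@]1(O[Si](C)(C)C(C)(C)C)[C@H]2O[C@H]2[C@@H](O)[C@H](N=[N+]=[N-])C1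
F4 | step 8 | 5β-azido-2α,3α-epoxy-1α-[(E)-2-iodoethenyl]-1β-(tert-butyldimethylsilyloxy)cyclohexan-4-one | I/C=C/[C@@]1(O[Si](C)(C)C(C)(C)C)[C@H]2O[C@H]2C(=O)[C@H](N=[N+]=[N-])C1
F5 | step 12 | 5α-amino-2α,3α-epoxy-1α-[(E)-2-iodoethenyl]-1β-(tert-butyldimethylsilyloxy)cyclohexan-4α-ol | I/C=C/[C@@]1(O[Si](C)(C)C(C)(C)C)[C@H]2O[C@H]2[C@@H](O)[C@@H](N)C1
F6 | step 12 | (2E,4E,6E)-N-[2α,3α-epoxy-4α-hydroxy-1α-((E)-2-iodoethenyl)-1β-(tert-butyldimethylsilyloxy)cyclohexan-5α-yl]-8-methylnona-2,4,6-trienamide (shikimate numbering) | I/C=C/[C@@]1(O[Si](C)(C)C(C)(C)C)[C@H]2O[C@H]2[C@@H](O)[C@@H](NC(=O)/C=C/C=C/C=C/C(C)C)C1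
F7 | step 12 | (2E,4E,6E)-N-[2α,3α-epoxy-1α-((E)-2-iodoethenyl)-4-oxo-1β-(tert-butyldimethylsilyloxy)cyclohexan-5α-yl]-8-methylnona-2,4,6-trienamide (shikimate numbering) | I/C=C/[C@@]1(O[Si](C)(C)C(C)(C)C)[C@H]2O[C@H]2C(=O)[C@@H](NC(=O)/C=C/C=C/C=C/C(C)C)C1
F8 | step 12 | 5-phenylselanyl derivative of F7 (either configuration at the selenium-bearing carbon) | I/C=C/[C@@]1(O[Si](C)(C)C(C)(C)C)[C@H]2O[C@H]2C(=O)C(NC(=O)/C=C/C=C/C=C/C(C)C)([Se]c3ccccc3)C1
F9 | step 17 | 5α-azido-2α,3α-epoxy-1β-hydroxy-1α-[(E)-2-iodoethenyl]cyclohexan-4-one | I/C=C/[C@@]1(O)[C@H]2O[C@H]2C(=O)[C@@H](N=[N+]=[N-])C1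
F10 | step 17 | 2-amino-5α,6α-epoxy-4β-hydroxy-4α-[(E)-2-iodoethenyl]cyclohex-2-en-1-one | NC1=C[C@@](O)(/C=C/I)[C@H]2O[C@H]2C1=O
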